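**Retrosynthetic overview**
1. 15 ⇐ four-fold TBS removal ⇐ 14 ⇐ axial reduction (L-Selectride) of THP-4-one 13 ⇐ cis-selective 1,4-reduction of dihydropyranone 12 ⇐ CBS reduction of the side-chain ketone of 11.
2. 11 ⇐ C3–Cs Michael addition of the only enolisable position (C3) of dihydropyranone 10 to dienone 9.
3. 10 ⇐ 5 ⇐ 4 ⇐ bisdemethoxycurcumin 3, by desymmetrising enantioselective oxa-Michael ring closure (the key step, and the only ring formed) and then mono-hydrogenation. Dienone 9 ⇐ raspberry ketone + p-coumaraldehyde.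
4. The ring is made first, and all four ring stereocentres follow from the single catalyst-set C2 centre. The acyclic side chain is appended afterwards.

Assumption: 4-hydroxybenzaldehyde, acetylacetone, raspberry ketone and p-coumaraldehyde are purchased, and a catalyst giving the (2S) enantiomer in step 2 is found by screening quinidine- and quinine-derived catalysts.

---

**Step 1**
Reactants: 1 (4-hydroxybenzaldehyde, 2 equiv), 2 (acetylacetone)
Product: 3 (bisdemethoxycurcumin, (1E,6E)-1,7-bis(4-hydroxyphenyl)hepta-1,6-diene-3,5-dione)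
Conditions: B2O3, B(OBu)3, n-BuNH2, EtOAc, 80 °C; then aq. HCl
Reagents that add atoms: none
Why: Boron chelation of acetylacetone blocks the central CH2, so both terminal methyls condense with the aldehyde (Pabon double Knoevenagel/aldol) to give the symmetric E,E-bis-enone; no stereocentres are formed.

**Step 2**
Reactants: 3
Product: 4 ((2S)-2-(4-hydroxyphenyl)-6-[(E)-2-(4-hydroxyphenyl)ethenyl]-2,3-dihydro-4H-pyran-4-one)
Conditions: quinidine- or quinine-derived bifunctional squaramide (10 mol%, pseudoenantiomer chosen for (2S)-4), toluene, 40 °C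
Reagents that add atoms: none
Why: Proposed new method: the diketone is a symmetric enol with two homotopic enone arms. The chiral H-bond-donor/base catalyst directs 6-endo-trig attack of the enol oxygen on one face of one arm, which sets C2 as S and turns the other arm into the C6 styryl group. The closest known reactions are the chalcone-to-flavanone oxa-Michael cyclisation and curcumin-to-cyclocurcumin cyclisation.

**Step 3**
Reactants: 4
Product: 5 ((2S)-2-(4-hydroxyphenyl)-6-[2-(4-hydroxyphenyl)ethyl]-2,3-dihydro-4H-pyran-4-one)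
Conditions: H2 (1 atm), RhCl(PPh3)3 (5 mol%), EtOH/benzene 1:1, 25 °C, about 1 equiv H2
Reagents that add atoms: none (H2 adds only hydrogen)
Why: Homogeneous hydrogenation takes the disubstituted exocyclic styryl alkene in preference to the trisubstituted, push-pull vinylogous-ester alkene, so the C6 phenethyl group forms and no stereocentre changes.

**Step 4**
Reactants: 6 (raspberry ketone, 4-(4-hydroxyphenyl)butan-2-one), 7 ((E)-p-coumaraldehyde)
Product: 8 ((4E,6E)-1,7-bis(4-hydroxyphenyl)hepta-4,6-dien-3-one)
Conditions: NaOH (4 equiv), EtOH/H2O, 50 °C; then HCl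
Reagents that add atoms: none
Why: Claisen–Schmidt condensation at the methyl of the ketone (the only enolisable α-CH3) gives the thermodynamic E,E-dienone.

**Step 5**
Reactants: 8
Product: 9 (bis-TBS ether of 8)
Conditions: TBSCl (2.4 equiv), imidazole, DMF, 25 °C
Reagents that add atoms: TBSCl, CC(C)(C)[Si](C)(C)Cl
Why: Silylation masks both phenols so the enolate chemistry in step 7 and the hydride reductions later are not quenched by phenoxides.

**Step 6**
Reactants: 5
Product: 10 (bis-TBS ether of 5)
Conditions: TBSCl (2.4 equiv), imidazole, DMF, 25 °C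
Reagents that add atoms: TBSCl, CC(C)(C)[Si](C)(C)Cl
Why: Same phenol protection; the C2 centre is untouched.

**Step 7**
Reactants: 10, 9
Product: 11 ((2S,3R)-3-[(1E,3S)-1,7-bis(4-TBSO-phenyl)-5-oxohept-1-en-3-yl]-2-(4-TBSO-phenyl)-6-[2-(4-TBSO-phenyl)ethyl]-2,3-dihydro-4H-pyran-4-one)
Conditions: LiHMDS (1.1 equiv), THF, −78 °C, 30 min; then 9 (1.0 equiv), −78 °C, 2 h; sat. NH4Cl
Reagents that add atoms: none
Why: Proposed new method: C3 is the only sp3 α-carbon of the vinylogous ester, so deprotonation is regiospecific. The enolate is trapped cold, before E1cB ring-opening, and attacks anti to the pseudo-axial 2-aryl group, giving 2,3-trans. It adds 1,4 to the dienone (C7' is aryl-hindered) through a chelated Z-enolate/E-enone chair-like TS, which is expected to give the syn C3/Cs relationship. The closest known reactions are flavanone-enolate C3 functionalisation and lithium-enolate Michael additions to enones.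

**Step 8**
Reactants: 11
Product: 12 (the (5S) alcohol of 11; C3′ carbinol)
Conditions: (R)-Me-CBS (20 mol%), catecholborane (1.5 equiv), toluene, −78 °C; then MeOH, aq. workup
Reagents that add atoms: none
Why: CBS reduction is reagent-controlled. The (R)-catalyst delivers hydride to the face that gives the S alcohol, with the branched CH2CH(R) side as the larger group. The unreactive vinylogous-ester carbonyl and the styryl alkene are untouched.

**Step 9**
Reactants: 12
Product: 13 ((2S,3R,6S)-THP-4-one, 2,6-cis, 3-equatorial)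
Conditions: L-Selectride (2.5 equiv), THF, −78 → −30 °C, 3 h; quench with NH4Cl at −30 °C
Reagents that add atoms: none (hydride only)
Why: Proposed new method: this is 1,4-hydride addition to the β-carbon C6 of the vinylogous ester. Axial delivery to the half-chair makes the phenethyl group equatorial, cis to the 2-aryl group, and the cold quench avoids E1cB ring-opening of the enolate. The closest known reaction is L-Selectride conjugate reduction of 2,3-dihydropyran-4-ones. The styryl alkene and aryl silyl ethers are inert to the hydride.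

**Step 10**
Reactants: 13
Product: 14 (tetra-TBS ether of the target, 4-axial alcohol)
Conditions: L-Selectride (3 equiv), THF, −78 °C, 2 h; then NaOH, H2O2
Reagents that add atoms: none
Why: The bulky hydride attacks the 2,6-cis-3-equatorial THP-4-one equatorially (Brown-type selectivity, as for 2-methylcyclohexanone → cis alcohol). This gives the axial 4-OH, cis to the C3 substituent, which sets C4 as S.

**Step 11**
Reactants: 14
Product: 15 (Blepharocalyxin C)
Conditions: TBAF (6 equiv), AcOH (6 equiv), THF, 0 → 25 °C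
Reagents that add atoms: none
Why: Buffered fluoride removes all four aryl TBS ethers. No ketone remains, so no epimerisation or retro-Michael is possible.

---

**Compound list**

| No. | Name | SMILES | Role |
|---|---|---|---|
| 1 | 4-hydroxybenzaldehyde | O=Cc1ccc(O)cc1 | starting material |
| 2 | acetylacetone | CC(=O)CC(C)=O | starting material |
| 3 | bisdemethoxycurcumin | O=C(/C=C/c1ccc(O)cc1)CC(=O)/C=C/c1ccc(O)cc1 | intermediate |
| 4 | (2S)-2-(4-hydroxyphenyl)-6-[(E)-4-hydroxystyryl]-2,3-dihydro-4H-pyran-4-one | O=C1C[C@@H](c2ccc(O)cc2)OC(/C=C/c2ccc(O)cc2)=C1 | intermediate |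
| 5 | (2S)-2-(4-hydroxyphenyl)-6-[2-(4-hydroxyphenyl)ethyl]-2,3-dihydro-4H-pyran-4-one | O=C1C[C@@H](c2ccc(O)cc2)OC(CCc2ccc(O)cc2)=C1 | intermediate |
| 6 | raspberry ketone | CC(=O)CCc1ccc(O)cc1 | starting material |
| 7 | (E)-p-coumaraldehyde | O=C/C=C/c1ccc(O)cc1 | starting material |
| 8 | (4E,6E)-1,7-bis(4-hydroxyphenyl)hepta-4,6-dien-3-one | O=C(CCc1ccc(O)cc1)/C=C/C=C/c1ccc(O)cc1 | intermediate |
| 9 | bis-TBS ether of 8 | O=C(CCc1ccc(O[Si](C)(C)C(C)(C)C)cc1)/C=C/C=C/c1ccc(O[Si](C)(C)C(C)(C)C)cc1 | intermediate |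
| 10 | bis-TBS ether of 5 | O=C1C[C@@H](c2ccc(O[Si](C)(C)C(C)(C)C)cc2)OC(CCc2ccc(O[Si](C)(C)C(C)(C)C)cc2)=C1 | intermediate |
| 11 | Michael adduct (dihydropyranone, side-chain ketone) | CC(C)(C)[Si](C)(C)Oc1ccc(cc1)/C=C/[C@H](CC(=O)CCc2ccc(O[Si](C)(C)C(C)(C)C)cc2)[C@@H]3[C@@H](c4ccc(O[Si](C)(C)C(C)(C)C)cc4)OC(CCc5ccc(O[Si](C)(C)C(C)(C)C)cc5)=CC3=O | intermediate |
| 12 | side-chain (S)-alcohol of 11 | CC(C)(C)[Si](C)(C)Oc1ccc(cc1)/C=C/[C@H](C[C@@H](O)CCc2ccc(O[Si](C)(C)C(C)(C)C)cc2)[C@@H]3[C@@H](c4ccc(O[Si](C)(C)C(C)(C)C)cc4)OC(CCc5ccc(O[Si](C)(C)C(C)(C)C)cc5)=CC3=O | intermediate |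
| 13 | THP-4-one (2,6-cis) | CC(C)(C)[Si](C)(C)Oc1ccc(cc1)/C=C/[C@H](C[C@@H](O)CCc2ccc(O[Si](C)(C)C(C)(C)C)cc2)[C@@H]3[C@@H](c4ccc(O[Si](C)(C)C(C)(C)C)cc4)O[C@@H](CCc5ccc(O[Si](C)(C)C(C)(C)C)cc5)CC3=O | intermediate |
| 14 | tetra-TBS ether of target | CC(C)(C)[Si](C)(C)Oc1ccc(cc1)/C=C/[C@H](C[C@@H](O)CCc2ccc(O[Si](C)(C)C(C)(C)C)cc2)[C@@H]3[C@@H](c4ccc(O[Si](C)(C)C(C)(C)C)cc4)O[C@@H](CCc5ccc(O[Si](C)(C)C(C)(C)C)cc5)C[C@@H]3O | intermediate |
| 15 | Blepharocalyxin C, (2S,3S,4S,6S)-3-[(1E,3S,5S)-5-hydroxy-1,7-bis(4-hydroxyphenyl)hept-1-en-3-yl]-2-(4-hydroxyphenyl)-6-[2-(4-hydroxyphenyl)ethyl]oxan-4-ol | Oc1ccc(/C=C/[C@H](C[C@@H](O)CCc2ccc(O)cc2)[C@@H]2[C@@H](c3ccc(O)cc3)O[C@@H](CCc3ccc(O)cc3)C[C@@H]2O)cc1 | target |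

**Totals:** 11 steps in all; longest linear sequence 9 steps (1 → 2 → 3 → 6 → 7 → 8 → 9 → 10 → 11).

**Three steps most likely to fail**
1. **Step 2 (desymmetrising oxa-Michael):** the enantioselectivity may be low, or the product may racemise by retro-oxa-Michael. Fallback: make racemic 4 with achiral base (piperidine/AcOH) and separate the enantiomers by preparative chiral SFC or HPLC, then carry the (2S) enantiomer forward.
2. **Step 7 (C3 Michael addition):** diastereocontrol at Cs may be poor, γ-deprotonation or ring-opening may compete, and Li-enolate proton transfer from the dienone is possible. Fallback: a domino oxa-Michael/Michael between the acyclic (S)-hydroxy-enone ArCH2CH2CH(OH)CH2COCH=CHAr (from desymmetrising mono-reduction of tetrahydro-bisdemethoxycurcumin) and 9 under catalytic base. Then epimerise with acid (retro-oxa-Michael/oxa-Michael) to the 2,6-cis, 3-equatorial THP.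
3. **Step 9 (conjugate reduction of the vinylogous ester):** the vinylogous ester is a poor acceptor, and warming can cause E1cB ring-opening of the enolate. Fallback: Brønsted-acid-promoted Hantzsch-ester transfer hydrogenation of the protonated vinylogous ester. This is a hydride-to-oxocarbenium pathway that leaves the styryl alkene alone.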